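**Plan**

- Retrosynthetic cuts: the exocyclic C1–C(=O)Ar bond (C1 enol triflate plus 4-(benzyloxy)benzaldehyde), then in ring A the C3a–C7a and C6–C7 bonds (furan plus tethered ynone), then C1–C7a (acetylide plus aldehyde), C2–aryl (α-arylation) and C3–C3a (conjugate Friedel–Crafts alkylation).
- Enabling feature: ring A is a resorcinol with oxygens on C4 and C6 and hydrogens on C5 and C7, it shares its C3a–C7a edge with ring B, and C7a carries C1. C3a–C4(O)–C5–C6(O) is therefore a 2-alkyl-3-methoxyfuran (ring oxygen becomes the C6–OH) and C7=C7a–C1 is the alkyne and carbonyl of an ynone.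
- Forward order: the chain furan–C3–C2–C1–C≡CH is built first (steps 1–4), rings B and A close together in step 5, the aroyl carbon is attached at C1 (steps 8–10), and the C1=C2 bond is saturated last.
- Stereochemistry: C3 comes from the iminium-catalysed Friedel–Crafts step and is kept. C2 is left free to epimerise. C1 and C2 are set together in step 11 by syn hydrogenation on the face opposite the C3 aryl group (all-cis, 1R,2R,3R).
- Protecting groups: methyl ethers up to the indanone, then benzyl ethers, so that the last step is neutral and the labile all-cis ketone never meets acid or base.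

Key step: step 5

Remark: the (2R,5R) antipode of the imidazolidinone is assigned from the usual shielding model of its E-iminium ion, which predicts the (R)-aldehyde 3. The indane numbering of the target (C1 to C7a) is used for all ring compounds.

**Route**

Step 1
Reactants: 1 3-methoxyfuran; 2 (E)-4-methoxycinnamaldehyde
Product: 3 (R)-3-(3-methoxyfuran-2-yl)-3-(4-methoxyphenyl)propanal
Conditions: (2R,5R)-5-benzyl-2-tert-butyl-3-methylimidazolidin-4-one·TFA (20 mol %), 1 (3 equiv), CH2Cl2/i-PrOH, −40 °C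
Reagents that add atoms: none
Why: Conjugate Friedel–Crafts alkylation under iminium catalysis, known for electron-rich heteroarenes and for 4-methoxycinnamaldehyde; the furan attacks through C2 (α to the ring oxygen, β-carbon of the enol ether), and the benzyl and tert-butyl groups of the catalyst leave one face of the E-iminium ion open, which sets the centre that becomes C3.

Step 2
Reactants: 3 (R)-3-(3-methoxyfuran-2-yl)-3-(4-methoxyphenyl)propanal; 4 1-bromo-3,5-dimethoxybenzene
Product: 5 (3R)-2-(3,5-dimethoxyphenyl)-3-(3-methoxyfuran-2-yl)-3-(4-methoxyphenyl)propanal (both C2 epimers)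
Conditions: Pd(OAc)2 (cat.), rac-BINAP, Cs2CO3, 1,4-dioxane, 80 °C
Reagents that add atoms: none
Why: Palladium-catalysed α-arylation of a linear aldehyde with an aryl bromide (oxidative addition to zerovalent palladium, caesium enolate, reductive elimination) forms the C2–aryl bond; the new centre is α to the carbonyl, forms as both epimers and needs no control because it is erased in step 8 and reset in step 11.

Step 3
Reactants: 5 (3R)-2-(3,5-dimethoxyphenyl)-3-(3-methoxyfuran-2-yl)-3-(4-methoxyphenyl)propanal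
Product: 6 (5R)-4-(3,5-dimethoxyphenyl)-5-(3-methoxyfuran-2-yl)-5-(4-methoxyphenyl)pent-1-yn-3-ol (epimers at C3 and C4)
Conditions: HC≡CMgBr, THF, −78 → 0 °C; then H2O
Reagents that add atoms: ethynylmagnesium bromide, C#C[Mg]Br
Why: 1,2-Addition of an alkynyl Grignard reagent to the aldehyde forms the C1–C7a bond and should outrun enolisation of the α-aryl aldehyde at low temperature; the carbinol epimers are not separated because the centre is oxidised in step 4.

Step 4
Reactants: 6 (5R)-4-(3,5-dimethoxyphenyl)-5-(3-methoxyfuran-2-yl)-5-(4-methoxyphenyl)pent-1-yn-3-ol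
Product: 7 (5R)-4-(3,5-dimethoxyphenyl)-5-(3-methoxyfuran-2-yl)-5-(4-methoxyphenyl)pent-1-yn-3-one (both C4 epimers)
Conditions: Dess–Martin periodinane, pyridine, CH2Cl2, 0 °C
Reagents that add atoms: none
Why: Dess–Martin oxidation of a propargylic alcohol to the ynone is mild, and pyridine buffers the acetic acid set free so that the acid-labile 2-alkyl-3-methoxyfuran survives; the ynone is used at once.

Step 5
Reactants: 7 (5R)-4-(3,5-dimethoxyphenyl)-5-(3-methoxyfuran-2-yl)-5-(4-methoxyphenyl)pent-1-yn-3-one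
Product: 9 (2R,3R)-2-(3,5-dimethoxyphenyl)-6-hydroxy-4-methoxy-3-(4-methoxyphenyl)indan-1-one, via oxanorbornadiene cycloadduct 8 (not isolated)
Conditions: PhMe, 80 °C; then DABCO (20 mol %), 60 °C
Reagents that add atoms: none
Why: Heating should bring about an intramolecular (4+2) cycloaddition in which furan C2 and C5 add across the ynone triple bond, forming C3a–C7a and C6–C7 and giving the 7-oxanorbornadiene 8; DABCO then adds reversibly to C7 of the strained enone, the resulting C1 enolate expels the bridge oxygen from C3a, and loss of the amine together with H-6 aromatises ring A, so that the furan oxygen becomes the C6 phenol and the furan methoxy group the C4 ether. The closest known reactions are the intramolecular Diels–Alder reaction of furans with tethered alkynones followed by opening of the oxygen bridge to a phenol, and the base-induced β-eliminative opening of 7-oxanorbornane-2-carbonyl compounds. Ring B closes as the five-membered ring of the three-atom tether (the C3a–C7a bond, carbonyl inside the tether), and ring A closes as the six-membered carbocycle of the cycloadduct and becomes aromatic when the bridge opens. No lasting stereocentre is formed: the bridgeheads C3a and C6 become sp2, C3 is not touched, and C2 settles in the 2,3-trans arrangement through the enol. The step needs one ring-fusion regiochemistry, which the tether fixes because only furan C2 and C5 can reach the alkyne, and cleavage of the C3a–O and not the C6–O bridge bond; the 4-methoxy group by itself would assist ionisation at C6 (vinylogous oxocarbenium ion), so acid is kept out, and the C1 carbonyl, which stands β to the C3a–O bond through C7a, together with the fact that only C6 carries a hydrogen, directs the opening to the C6 phenol.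

Step 6
Reactants: 9 (2R,3R)-2-(3,5-dimethoxyphenyl)-6-hydroxy-4-methoxy-3-(4-methoxyphenyl)indan-1-one
Product: 10 (2R,3R)-2-(3,5-dihydroxyphenyl)-4,6-dihydroxy-3-(4-hydroxyphenyl)indan-1-one
Conditions: BBr3 (excess), CH2Cl2, −78 °C → rt; then H2O
Reagents that add atoms: none
Why: Exhaustive cleavage of the four aryl methyl ethers by BBr3 (boron–oxygen complexation, bromide attack on methyl) is standard for this 2,3-diarylindanone class and is placed here because the ketone tolerates it, C3 is not acidic and C2 simply stays trans.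

Step 7
Reactants: 10 (2R,3R)-2-(3,5-dihydroxyphenyl)-4,6-dihydroxy-3-(4-hydroxyphenyl)indan-1-one
Product: 11 (2R,3R)-4,6-bis(benzyloxy)-3-[4-(benzyloxy)phenyl]-2-[3,5-bis(benzyloxy)phenyl]indan-1-one
Conditions: BnBr (6 equiv), K2CO3, acetone, 56 °C, under argon
Reagents that add atoms: benzyl bromide, BrCc1ccccc1
Why: Williamson etherification of the five phenols, in which the phenoxides should react far faster than the hindered C2 enolate; benzyl groups are chosen so that step 11 removes them without acid or base.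

Step 8
Reactants: 11 (2R,3R)-4,6-bis(benzyloxy)-3-[4-(benzyloxy)phenyl]-2-[3,5-bis(benzyloxy)phenyl]indan-1-one
Product: 13 (3R)-4,6-bis(benzyloxy)-3-[4-(benzyloxy)phenyl]-2-[3,5-bis(benzyloxy)phenyl]-3H-inden-1-yl trifluoromethanesulfonate, via potassium enolate 12 (not isolated)
Conditions: KN(SiMe3)2 (1.0 equiv), THF, −78 °C; then N-(5-chloropyridin-2-yl)triflimide (1.2 equiv), −78 → −40 °C
Reagents that add atoms: N-(5-chloropyridin-2-yl)-1,1,1-trifluoro-N-(trifluoromethylsulfonyl)methanesulfonamide, O=S(=O)(N(c1ccc(Cl)cn1)S(=O)(=O)C(F)(F)F)C(F)(F)F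
Why: Deprotonation at C2, the only α-position, gives the indenolate 12, which the pyridyl triflimide O-sulfonylates to the C1 enol triflate (standard vinyl triflate formation); C2 becomes sp2 on purpose, and one equivalent of base at low temperature with the triflimide in excess should keep the indenyl-type C3–H from being removed.

Step 9
Reactants: 13 C1 enol triflate; 14 4-(benzyloxy)benzaldehyde
Product: 15 [4-(benzyloxy)phenyl]{(3S)-4,6-bis(benzyloxy)-3-[4-(benzyloxy)phenyl]-2-[3,5-bis(benzyloxy)phenyl]-3H-inden-1-yl}methanol (both carbinol epimers)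
Conditions: CrCl2 (6 equiv), NiCl2 (2 mol %), DMF, rt
Reagents that add atoms: none
Why: Nozaki–Hiyama–Kishi coupling, in which zerovalent nickel made in the flask inserts into the vinyl C–OTf bond and the vinyl group passes to trivalent chromium and adds to the aldehyde only, under non-basic conditions that leave the C3–H alone; both carbinol epimers are taken on.

Step 10
Reactants: 15 indenyl carbinol
Product: 16 [4-(benzyloxy)phenyl]{(3S)-4,6-bis(benzyloxy)-3-[4-(benzyloxy)phenyl]-2-[3,5-bis(benzyloxy)phenyl]-3H-inden-1-yl}methanone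
Conditions: Dess–Martin periodinane, CH2Cl2, 0 °C
Reagents that add atoms: none
Why: Dess–Martin oxidation of the doubly activated (allylic and benzylic) alcohol gives the 1-aroylindene without base, so that the vinylogous α-hydrogen at C3 should not be exchanged.

Step 11
Reactants: 16 hexabenzyl 1-aroylindene
Product: 18 [(1R,2R,3R)-2-(3,5-dihydroxyphenyl)-4,6-dihydroxy-3-(4-hydroxyphenyl)indan-1-yl](4-hydroxyphenyl)methanone, via hexaphenol enone 17 (not isolated)
Conditions: H2 (3 atm), 10% Pd/C, EtOAc/MeOH, rt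
Reagents that add atoms: none
Why: Heterogeneous hydrogenation should first hydrogenolyse the six benzyl ethers to 17 and then add H2 syn to the tetrasubstituted C1=C2 bond from the face opposite the C3 aryl group, which sets C1 and C2 so that all three substituents are cis (1R,2R,3R); the medium is neutral, so the epimerisable C1 centre of the product is not disturbed.

**Compound list**

The C3 descriptor changes between R and S along the route only because substituent priorities change; the centre itself is not touched after step 1.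

1 | 3-methoxyfuran | COc1ccoc1 | starting material
2 | (E)-4-methoxycinnamaldehyde | COc1ccc(/C=C/C=O)cc1 | starting material
3 | (R)-3-(3-methoxyfuran-2-yl)-3-(4-methoxyphenyl)propanal | COc1ccoc1[C@@H](c1ccc(OC)cc1)CC=O | intermediate
4 | 1-bromo-3,5-dimethoxybenzene | COc1cc(Br)cc(OC)c1 | starting material
5 | (3R)-2-(3,5-dimethoxyphenyl)-3-(3-methoxyfuran-2-yl)-3-(4-methoxyphenyl)propanal, both C2 epimers | COc1ccoc1[C@@H](c1ccc(OC)cc1)C(c1cc(OC)cc(OC)c1)C=O | intermediate
6 | (5R)-4-(3,5-dimethoxyphenyl)-5-(3-methoxyfuran-2-yl)-5-(4-methoxyphenyl)pent-1-yn-3-ol, epimers at C3 and C4 | COc1ccoc1[C@@H](c1ccc(OC)cc1)C(c1cc(OC)cc(OC)c1)C(O)C#C | intermediate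
7 | (5R)-4-(3,5-dimethoxyphenyl)-5-(3-methoxyfuran-2-yl)-5-(4-methoxyphenyl)pent-1-yn-3-one, both C4 epimers | COc1ccoc1[C@@H](c1ccc(OC)cc1)C(c1cc(OC)cc(OC)c1)C(=O)C#C | intermediate
8 | (3R)-2-(3,5-dimethoxyphenyl)-4-methoxy-3-(4-methoxyphenyl)-2,3-dihydro-3a,6-epoxyinden-1(6H)-one (7-oxanorbornadiene cycloadduct, oxygen bridge from C3a to C6; bridge diastereomers and C2 epimers) | O=C1C(c2cc(OC)cc(OC)c2)[C@H](c2ccc(OC)cc2)C2(O3)C(OC)=CC3C=C12 | intermediate
9 | (2R,3R)-2-(3,5-dimethoxyphenyl)-6-hydroxy-4-methoxy-3-(4-methoxyphenyl)indan-1-one (2,3-trans) | O=C1c2cc(O)cc(OC)c2[C@@H](c2ccc(OC)cc2)[C@@H]1c1cc(OC)cc(OC)c1 | intermediate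
10 | (2R,3R)-2-(3,5-dihydroxyphenyl)-4,6-dihydroxy-3-(4-hydroxyphenyl)indan-1-one (2,3-trans) | O=C1c2cc(O)cc(O)c2[C@@H](c2ccc(O)cc2)[C@@H]1c1cc(O)cc(O)c1 | intermediate
11 | (2R,3R)-4,6-bis(benzyloxy)-3-[4-(benzyloxy)phenyl]-2-[3,5-bis(benzyloxy)phenyl]indan-1-one | O=C1c2cc(OCc3ccccc3)cc(OCc3ccccc3)c2[C@@H](c2ccc(OCc3ccccc3)cc2)[C@@H]1c1cc(OCc2ccccc2)cc(OCc2ccccc2)c1 | intermediate
12 | potassium enolate of 11 (potassium indenolate, C3 unchanged) | [K+].[O-]C1=C(c2cc(OCc3ccccc3)cc(OCc3ccccc3)c2)[C@H](c2ccc(OCc3ccccc3)cc2)c2c(OCc3ccccc3)cc(OCc3ccccc3)cc12 | intermediate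
13 | (3R)-4,6-bis(benzyloxy)-3-[4-(benzyloxy)phenyl]-2-[3,5-bis(benzyloxy)phenyl]-3H-inden-1-yl trifluoromethanesulfonate (target numbering, C1 enol triflate) | O=S(=O)(OC1=C(c2cc(OCc3ccccc3)cc(OCc3ccccc3)c2)[C@H](c2ccc(OCc3ccccc3)cc2)c2c(OCc3ccccc3)cc(OCc3ccccc3)cc12)C(F)(F)F | intermediate
14 | 4-(benzyloxy)benzaldehyde | O=Cc1ccc(OCc2ccccc2)cc1 | starting material
15 | [4-(benzyloxy)phenyl]{(3S)-4,6-bis(benzyloxy)-3-[4-(benzyloxy)phenyl]-2-[3,5-bis(benzyloxy)phenyl]-3H-inden-1-yl}methanol, both carbinol epimers | OC(c1ccc(OCc2ccccc2)cc1)C1=C(c2cc(OCc3ccccc3)cc(OCc3ccccc3)c2)[C@H](c2ccc(OCc3ccccc3)cc2)c2c(OCc3ccccc3)cc(OCc3ccccc3)cc12 | intermediate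
16 | [4-(benzyloxy)phenyl]{(3S)-4,6-bis(benzyloxy)-3-[4-(benzyloxy)phenyl]-2-[3,5-bis(benzyloxy)phenyl]-3H-inden-1-yl}methanone | O=C(c1ccc(OCc2ccccc2)cc1)C1=C(c2cc(OCc3ccccc3)cc(OCc3ccccc3)c2)[C@H](c2ccc(OCc3ccccc3)cc2)c2c(OCc3ccccc3)cc(OCc3ccccc3)cc12 | intermediate
17 | [(3S)-2-(3,5-dihydroxyphenyl)-4,6-dihydroxy-3-(4-hydroxyphenyl)-3H-inden-1-yl](4-hydroxyphenyl)methanone | O=C(c1ccc(O)cc1)C1=C(c2cc(O)cc(O)c2)[C@H](c2ccc(O)cc2)c2c(O)cc(O)cc12 | intermediate
18 | [(1R,2R,3R)-2-(3,5-dihydroxyphenyl)-4,6-dihydroxy-3-(4-hydroxyphenyl)indan-1-yl](4-hydroxyphenyl)methanone, all-cis | O=C(c1ccc(O)cc1)[C@H]1c2cc(O)cc(O)c2[C@@H](c2ccc(O)cc2)[C@H]1c1cc(O)cc(O)c1 | target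

**Step count**

Total: 11 steps. Longest linear sequence: 11 steps (from 1 and 2 to 18).

**Steps most likely to fail**

1. Step 5. The bridge may open the wrong way if traces of acid let the 4-methoxy group ionise the C6–O bond, the amine may fail to add or to turn over, or the terminal ynone may oligomerise before it cyclises. Fallback, from 7 back to 9: the ynone 7 is heated alone in toluene at 80 °C in base-washed glassware and the cycloadduct 8 is taken on after evaporation. Thiophenol with catalytic Et3N in CH2Cl2 should add to C7 (thia-Michael addition, well known for oxanorbornadienes that carry an acceptor) to give (3R)-2-(3,5-dimethoxyphenyl)-4-methoxy-3-(4-methoxyphenyl)-7-(phenylsulfanyl)-2,3,7,7a-tetrahydro-3a,6-epoxyinden-1(6H)-one F1, which has a hydrogen on C7a. DBU in THF then enolises C1/C7a, the enolate expels the C3a oxygen as in the classical base-induced opening of 7-oxanorbornyl ketones, and loss of thiophenol across C6–C7 should give 9.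

2. Step 2. The linear aldehyde may undergo aldol self-condensation under carbonate, the free C5 position of the furan may be arylated instead, or the catalyst may stall on the hindered enolate. Fallback, from 3 back to 10, with the arylation moved to the ketone stage: HC≡CMgBr adds to 3 to give (5R)-5-(3-methoxyfuran-2-yl)-5-(4-methoxyphenyl)pent-1-yn-3-ol F2, and Dess–Martin periodinane with pyridine gives (5R)-5-(3-methoxyfuran-2-yl)-5-(4-methoxyphenyl)pent-1-yn-3-one F3. Heating in toluene and then DABCO, as in step 5, should lead through (3R)-4-methoxy-3-(4-methoxyphenyl)-2,3-dihydro-3a,6-epoxyinden-1(6H)-one F4 to (3R)-6-hydroxy-4-methoxy-3-(4-methoxyphenyl)indan-1-one F5. MeI and K2CO3 in acetone give (3R)-4,6-dimethoxy-3-(4-methoxyphenyl)indan-1-one F6. Palladium-catalysed α-arylation of this ketone with 4 (Pd(OAc)2, 2-dicyclohexylphosphino-2′,4′,6′-triisopropylbiphenyl, NaOt-Bu, toluene, 80 °C), a far more robust reaction than the aldehyde arylation, should give (2R,3R)-2-(3,5-dimethoxyphenyl)-4,6-dimethoxy-3-(4-methoxyphenyl)indan-1-one F7, and BBr3 converts it into 10.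

3. Step 11. The double bond may migrate on the palladium surface (a 1,3-hydrogen shift that scrambles C3), the facial selectivity on the tetrasubstituted alkene may be poor, or the aryl ketone may be over-reduced. Fallback, from 15 back to 18, in which the alkene is saturated before the ketone exists: directed homogeneous hydrogenation of the allylic alcohol 15 with [Ir(cod)(PCy3)(py)]PF6 and H2 in CH2Cl2 should add hydrogen anti to the C3 aryl group and give [4-(benzyloxy)phenyl]{(1R,2R,3R)-4,6-bis(benzyloxy)-3-[4-(benzyloxy)phenyl]-2-[3,5-bis(benzyloxy)phenyl]indan-1-yl}methanol F8. Dess–Martin periodinane gives [4-(benzyloxy)phenyl]{(1R,2R,3R)-4,6-bis(benzyloxy)-3-[4-(benzyloxy)phenyl]-2-[3,5-bis(benzyloxy)phenyl]indan-1-yl}methanone F9, and hydrogenolysis (H2, 10% Pd/C, EtOAc) then only has to remove the benzyl groups to give 18.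

**Further compounds**

F1 | step 5 | (3R)-2-(3,5-dimethoxyphenyl)-4-methoxy-3-(4-methoxyphenyl)-7-(phenylsulfanyl)-2,3,7,7a-tetrahydro-3a,6-epoxyinden-1(6H)-one | O=C1C(c2cc(OC)cc(OC)c2)[C@H](c2ccc(OC)cc2)C2(O3)C(OC)=CC3C(Sc3ccccc3)C12
F2 | step 2 | (5R)-5-(3-methoxyfuran-2-yl)-5-(4-methoxyphenyl)pent-1-yn-3-ol | COc1ccoc1[C@@H](c1ccc(OC)cc1)CC(O)C#C
F3 | step 2 | (5R)-5-(3-methoxyfuran-2-yl)-5-(4-methoxyphenyl)pent-1-yn-3-one | COc1ccoc1[C@@H](c1ccc(OC)cc1)CC(=O)C#C
F4 | step 2 | (3R)-4-methoxy-3-(4-methoxyphenyl)-2,3-dihydro-3a,6-epoxyinden-1(6H)-one | O=C1C[C@H](c2ccc(OC)cc2)C2(O3)C(OC)=CC3C=C12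
F5 | step 2 | (3R)-6-hydroxy-4-methoxy-3-(4-methoxyphenyl)indan-1-one | O=C1C[C@H](c2ccc(OC)cc2)c2c(OC)cc(O)cc12
F6 | step 2 | (3R)-4,6-dimethoxy-3-(4-methoxyphenyl)indan-1-one | O=C1C[C@H](c2ccc(OC)cc2)c2c(OC)cc(OC)cc12
F7 | step 2 | (2R,3R)-2-(3,5-dimethoxyphenyl)-4,6-dimethoxy-3-(4-methoxyphenyl)indan-1-one | O=C1c2cc(OC)cc(OC)c2[C@@H](c2ccc(OC)cc2)[C@@H]1c1cc(OC)cc(OC)c1
F8 | step 11 | [4-(benzyloxy)phenyl]{(1R,2R,3R)-4,6-bis(benzyloxy)-3-[4-(benzyloxy)phenyl]-2-[3,5-bis(benzyloxy)phenyl]indan-1-yl}methanol | OC(c1ccc(OCc2ccccc2)cc1)[C@H]1c2cc(OCc3ccccc3)cc(OCc3ccccc3)c2[C@@H](c2ccc(OCc3ccccc3)cc2)[C@H]1c1cc(OCc2ccccc2)cc(OCc2ccccc2)c1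
F9 | step 11 | [4-(benzyloxy)phenyl]{(1R,2R,3R)-4,6-bis(benzyloxy)-3-[4-(benzyloxy)phenyl]-2-[3,5-bis(benzyloxy)phenyl]indan-1-yl}methanone | O=C(c1ccc(OCc2ccccc2)cc1)[C@H]1c2cc(OCc3ccccc3)cc(OCc3ccccc3)c2[C@@H](c2ccc(OCc3ccccc3)cc2)[C@H]1c1cc(OCc2ccccc2)cc(OCc2ccccc2)c1
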